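Labdane numbering is used. The route rests on the C9–C11 disconnection beside the quaternary ring-fusion carbon C10. In ring B, the C8(=CH2)–C9(side chain)–C10(CH3) triad is the retron of a conjugate addition/aldol sequence on a 20-nor Δ9(10)-8-ketone: Me2CuLi adds at C10 cis to 5-H, setting the cis ring fusion, and the regiodefined C8 enolate captures the C11–C15 aldehyde at C9, so one flask forges C9–C11 and the C10 quaternary centre. The precursor is a bicyclic enone ester lacking both ring methyls, from an auxiliary-controlled Diels–Alder reaction; dehydration, hydrogenation, methylenation, C4 methylation and caffeoylation complete the target.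

Key step: step 10

Remark: read literally, the SMILES describes the (4S,5S,9R,10R,13S) isomer, a cis-fused decalin (5-H and 10-CH3 cis) with the C9 side chain trans to 10-CH3, and the route is built for exactly this isomer. β denotes the face of the C10 methyl, TBS = tert-butyldimethylsilyl, TMSE = 2-(trimethylsilyl)ethyl, and 1, 5, 10 and 23 are assumed to be commercial.

Step 1
Reactants: 1 1,4-dioxaspiro[4.5]decan-7-one
Product: 3 1,4-dioxaspiro[4.5]dec-7-en-7-yl trifluoromethanesulfonate, via lithium enolate 2 (not isolated)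
Conditions: LDA, THF, −78 °C; then PhNTf2, −78 → 0 °C; aq NH4Cl
Reagents that add atoms: N-phenylbis(trifluoromethanesulfonimide), O=S(=O)(N(c1ccccc1)S(=O)(=O)C(F)(F)F)C(F)(F)F
Why: Kinetic deprotonation should occur at the α-CH2 remote from the ketal (the other α-CH2 is shielded by the spiro centre), and O-sulfonylation of the enolate gives the regiodefined enol triflate (enol triflate formation).

Step 2
Reactants: 3 1,4-dioxaspiro[4.5]dec-7-en-7-yl trifluoromethanesulfonate
Product: 4 7-ethenyl-1,4-dioxaspiro[4.5]dec-7-ene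
Conditions: tributyl(vinyl)stannane, Pd(PPh3)4 (5 mol%), LiCl, THF, 65 °C
Reagents that add atoms: tributyl(vinyl)stannane, C=C[Sn](CCCC)(CCCC)CCCC
Why: Stille cross-coupling of the enol triflate (LiCl assists transmetallation) should give the 1-vinylcyclohexene-type diene without touching the ketal.

Step 3
Reactants: 5 (S)-4-benzyl-1,3-oxazolidin-2-one
Product: 6 (S)-3-acryloyl-4-benzyl-1,3-oxazolidin-2-one
Conditions: acryloyl chloride, Et3N, LiCl, THF, −20 °C → rt
Reagents that add atoms: acryloyl chloride, C=CC(=O)Cl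
Why: Mild N-acylation of the oxazolidinone (imide formation) under LiCl/Et3N conditions avoids strongly basic conditions that polymerise the acryloyl unit.

Step 4
Reactants: 4 7-ethenyl-1,4-dioxaspiro[4.5]dec-7-ene; 6 (S)-3-acryloyl-4-benzyl-1,3-oxazolidin-2-one
Product: 7 (4S)-4-benzyl-3-{[(1R,8aR)-6,6-(ethylenedioxy)-1,2,3,5,6,7,8,8a-octahydronaphthalen-1-yl]carbonyl}-1,3-oxazolidin-2-one (1-H and 8a-H cis)
Conditions: Et2AlCl (1.4 equiv), CH2Cl2, −78 °C
Reagents that add atoms: none
Why: Lewis-acid-promoted Diels–Alder reaction in which the Al-chelated s-cis acryloyl imide is attacked on its Cα-si face (the benzyl group shields the re face) through an endo transition state with "ortho" regiochemistry (vinyl CH2 terminus to the acrylate β-carbon), which sets C5 (5-H of the target) and places 4-H cis to 5-H.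

Step 5
Reactants: 7 Diels–Alder imide
Product: 8 2-(trimethylsilyl)ethyl (1R,8aR)-6,6-(ethylenedioxy)-1,2,3,5,6,7,8,8a-octahydronaphthalene-1-carboxylate
Conditions: TMSCH2CH2OH, n-BuLi, THF, −78 → 0 °C; aq NH4Cl
Reagents that add atoms: 2-(trimethylsilyl)ethanol (as its lithium alkoxide), C[Si](C)(C)CCO
Why: Lithium alkoxide transesterification at the exocyclic imide carbonyl releases the auxiliary and installs the fluoride-labile TMSE ester; any C4 epimerisation is inconsequential because C4 is re-formed in step 14.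

Step 6
Reactants: 8 TMSE ester ketal
Product: 9 2-(trimethylsilyl)ethyl (1R,8aR)-6-oxo-1,2,3,4,6,7,8,8a-octahydronaphthalene-1-carboxylate (labdane numbering: 20-nor Δ9(10)-8-ketone, 4-H and 5-H cis)
Conditions: 1 M HCl, THF, rt
Reagents that add atoms: water, O
Why: Acidic ketal hydrolysis followed by acid-catalysed migration of the β,γ-double bond into conjugation (via the C8 dienol, protonation at C1) should give the enone without involving C5, provided equilibration is not prolonged.

Step 7
Reactants: 10 (R)-5-methoxy-3-methyl-5-oxopentanoic acid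
Product: 11 methyl (R)-5-hydroxy-3-methylpentanoate
Conditions: BH3·SMe2, THF, 0 °C → rt; aqueous work-up
Reagents that add atoms: none
Why: Borane reduction of the carboxylic acid (via the acyloxyborane) is much faster than that of the methyl ester, so the two ends of the glutarate are differentiated and the acid terminus becomes C15.

Step 8
Reactants: 11 methyl (R)-5-hydroxy-3-methylpentanoate
Product: 12 methyl (R)-5-(tert-butyldimethylsilyloxy)-3-methylpentanoate
Conditions: TBSCl, imidazole, DMF, 0 °C → rt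
Reagents that add atoms: tert-butyldimethylsilyl chloride, CC(C)(C)[Si](C)(C)Cl
Why: Silyl ether protection of the primary alcohol prevents lactonisation and survives all steps up to step 15.

Step 9
Reactants: 12 methyl (R)-5-(tert-butyldimethylsilyloxy)-3-methylpentanoate
Product: 13 (R)-5-(tert-butyldimethylsilyloxy)-3-methylpentanal
Conditions: DIBAL-H (1.05 equiv), CH2Cl2, −78 °C; Rochelle salt
Reagents that add atoms: none
Why: Partial ester reduction, in which the tetrahedral aluminium hemiacetal is stable at −78 °C and collapses to the aldehyde (future C11) only on work-up.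

Step 10
Reactants: 9 bicyclic enone TMSE ester; 13 (R)-5-(tert-butyldimethylsilyloxy)-3-methylpentanal
Product: 15 2-(trimethylsilyl)ethyl 15-(TBS-oxy)-11-hydroxy-8-oxo-17,18-dinorlabdan-19-oate with 4β-H (ester α) 5β-H and 10β-CH3 (cis-fused; C9 and C11 epimer mixture; C13 as in 13), via lithium enolate 14 (not isolated)
Conditions: Me2CuLi (from CuI and 2 MeLi), Et2O, −20 → 0 °C; then 13, THF, −78 °C; aq NH4Cl
Reagents that add atoms: lithium dimethylcuprate (from MeLi and CuI), [Li+].C[Cu-]C
Why: Me2CuLi transfers methyl to the β-carbon C10 of enone 9 (π-complex, Cu(III) adduct, reductive elimination) and leaves the regiodefined lithium enolate 14 (C8=C9), which adds through C9 to the aldehyde carbon of 13 (future C11) in a closed aldol transition state, so the C10–CH3 and C9–C11 bonds are made in one flask. The closest known reaction type is the three-component conjugate addition/enolate–aldehyde trapping of cyclic enones. No ring is closed. C10 is controlled by the existing C5 centre: stereoelectronically axial attack on ring B occurs on the face of 5-H, where the entering methyl is equatorial to ring A and avoids the α-face C4 ester, which gives the cis ring fusion; C9 and C11 form as mixtures that are erased (C11) or reset (C9) in steps 11 and 12. The step needs 1,4- over 1,2-addition and C9 over C7 reactivity, secured by the soft cuprate and by using the enolate at −78 °C before it can equilibrate; the secondary TMSE ester and the silyl ether are inert.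

Step 11
Reactants: 15 aldol adduct
Product: 17 2-(trimethylsilyl)ethyl 15-(TBS-oxy)-8-oxo-17,18-dinorlabd-9(11)-en-19-oate with 4β-H 5β-H 10β-CH3 (E/Z mixture), via C11 mesylate 16 (not isolated)
Conditions: MsCl, Et3N, CH2Cl2, 0 °C; then DBU, rt
Reagents that add atoms: none
Why: Mesylation and E1cB elimination through the C9 enolate complete an aldol condensation and should give the conjugated C9=C11 enone from every aldol diastereomer.

Step 12
Reactants: 17 exocyclic enone
Product: 18 2-(trimethylsilyl)ethyl (13S)-15-(TBS-oxy)-8-oxo-17,18-dinorlabdan-19-oate with 4β-H 5β-H 9β-H 10β-CH3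
Conditions: H2 (1 atm), 10% Pd/C, EtOAc, rt
Reagents that add atoms: none
Why: Heterogeneous hydrogenation should add H2 to the enone C=C from the convex β-face of the cis-decalin (the α-face of C9 is blocked by axial C1 of ring A), placing 9-H β and the chain α-equatorial, which is also the more stable C9 epimer should any epimerisation occur.

Step 13
Reactants: 18 C8 ketone
Product: 19 2-(trimethylsilyl)ethyl (13S)-15-(TBS-oxy)-18-norlabd-8(17)-en-19-oate with 4β-H 5β-H 9β-H 10β-CH3
Conditions: Zn, CH2Br2, TiCl4 (preformed reagent), THF/CH2Cl2, 0 °C → rt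
Reagents that add atoms: dibromomethane, BrCBr
Why: Takai–Lombardo methylenation converts the hindered C8 ketone into the exocyclic methylene under non-basic conditions, so the epimerisable C9 centre and the ester are untouched.

Step 14
Reactants: 19 C4-H ester
Product: 21 2-(trimethylsilyl)ethyl (4S,5S,9R,10R,13S)-15-(TBS-oxy)labd-8(17)-en-19-oate (4α-CH3, ester β), via lithium ester enolate 20 (not isolated)
Conditions: LDA, THF, −78 → −20 °C; then MeI, DMPU, −78 → 0 °C
Reagents that add atoms: iodomethane, CI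
Why: Ester enolate alkylation in which, in the chair conformer fixed by the equatorial C9 chain, the β (axial) face of C4 is blocked by the syn-axial C10 methyl, so MeI should enter equatorially from the α-face and leave the ester β-axial, as in the alkylation of resin-acid-type C4 ester enolates.

Step 15
Reactants: 21 fully substituted TMSE ester
Product: 22 2-(trimethylsilyl)ethyl (4S,5S,9R,10R,13S)-15-hydroxylabd-8(17)-en-19-oate
Conditions: CSA (10 mol%), MeOH/CH2Cl2, 0 °C
Reagents that add atoms: none
Why: Acid-catalysed methanolysis removes the primary TBS ether, while the TMSE ester and the exocyclic alkene should survive the cold, mildly acidic conditions.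

Step 16
Reactants: 23 caffeic acid
Product: 25 (E)-3-[3,4-bis(tert-butyldimethylsilyloxy)phenyl]prop-2-enoic acid, via tris-silylated caffeate 24 (not isolated)
Conditions: TBSCl (3.5 equiv), imidazole, DMF, rt; then AcOH/THF/H2O, rt
Reagents that add atoms: tert-butyldimethylsilyl chloride, CC(C)(C)[Si](C)(C)Cl
Why: Exhaustive silylation followed by selective hydrolysis of the labile silyl ester frees the acid and keeps both aryl silyl ethers.

Step 17
Reactants: 22 C15 alcohol; 25 bis-TBS caffeic acid
Product: 26 2-(trimethylsilyl)ethyl (4S,5S,9R,10R,13S)-15-{(E)-3-[3,4-bis(tert-butyldimethylsilyloxy)phenyl]prop-2-enoyloxy}labd-8(17)-en-19-oate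
Conditions: EDC·HCl, DMAP (cat.), CH2Cl2, rt
Reagents that add atoms: none
Why: Steglich-type carbodiimide esterification acylates the primary C15 alcohol and retains the (E)-cinnamate geometry.

Step 18
Reactants: 26 protected caffeate
Product: 27 (4S,5S,9R,10R,13S)-15-[(E)-3-(3,4-dihydroxyphenyl)prop-2-enoyloxy]labd-8(17)-en-19-oic acid (target)
Conditions: TBAF (6 equiv), THF, 0 °C → rt, Ar; aq NH4Cl
Reagents that add atoms: none
Why: Fluoride cleaves both aryl silyl ethers and, by β-elimination of the 2-silylethyl group (loss of ethene), the hindered C19 ester without hydrolytic conditions, so the cinnamate ester and the exocyclic alkene should be preserved.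

Compound list
1 | 1,4-dioxaspiro[4.5]decan-7-one | O=C1CCCC2(C1)OCCO2 | starting material
2 | lithium 1,4-dioxaspiro[4.5]dec-7-en-7-olate | [Li]OC1=CCCC2(C1)OCCO2 | intermediate (not isolated)
3 | 1,4-dioxaspiro[4.5]dec-7-en-7-yl trifluoromethanesulfonate | O=S(=O)(OC1=CCCC2(C1)OCCO2)C(F)(F)F | intermediate
4 | 7-ethenyl-1,4-dioxaspiro[4.5]dec-7-ene | C=CC1=CCCC2(C1)OCCO2 | intermediate
5 | (S)-4-benzyl-1,3-oxazolidin-2-one | O=C1N[C@@H](Cc2ccccc2)CO1 | starting material
6 | (S)-3-acryloyl-4-benzyl-1,3-oxazolidin-2-one | C=CC(=O)N1C(=O)OC[C@@H]1Cc1ccccc1 | intermediate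
7 | (4S)-4-benzyl-3-{[(1R,8aR)-6,6-(ethylenedioxy)-1,2,3,5,6,7,8,8a-octahydronaphthalen-1-yl]carbonyl}-1,3-oxazolidin-2-one | O1CCOC12CC[C@H]3C(C2)=CCC[C@H]3C(=O)N1C(=O)OC[C@@H]1Cc1ccccc1 | intermediate
8 | 2-(trimethylsilyl)ethyl (1R,8aR)-6,6-(ethylenedioxy)-1,2,3,5,6,7,8,8a-octahydronaphthalene-1-carboxylate | O1CCOC12CC[C@H]3C(C2)=CCC[C@H]3C(=O)OCC[Si](C)(C)C | intermediate
9 | 2-(trimethylsilyl)ethyl (1R,8aR)-6-oxo-1,2,3,4,6,7,8,8a-octahydronaphthalene-1-carboxylate | O=C1CC[C@H]2C(=C1)CCC[C@H]2C(=O)OCC[Si](C)(C)C | intermediate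
10 | (R)-5-methoxy-3-methyl-5-oxopentanoic acid (methyl hydrogen (R)-3-methylglutarate) | COC(=O)C[C@H](C)CC(=O)O | starting material
11 | methyl (R)-5-hydroxy-3-methylpentanoate | COC(=O)C[C@H](C)CCO | intermediate
12 | methyl (R)-5-(tert-butyldimethylsilyloxy)-3-methylpentanoate | COC(=O)C[C@H](C)CCO[Si](C)(C)C(C)(C)C | intermediate
13 | (R)-5-(tert-butyldimethylsilyloxy)-3-methylpentanal | O=CC[C@H](C)CCO[Si](C)(C)C(C)(C)C | intermediate
14 | lithium C8(9)-enolate of the C10-methylated cis-decalone (4β-H, 5β-H, 10β-CH3) | [Li]OC=1CC[C@H]2[C@](C)(CCC[C@H]2C(=O)OCC[Si](C)(C)C)C=1 | intermediate (not isolated)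
15 | 2-(trimethylsilyl)ethyl 15-(TBS-oxy)-11-hydroxy-8-oxo-17,18-dinorlabdan-19-oate (4β-H, 5β-H, 10β-CH3; C9/C11 mixture) | O=C1CC[C@H]2[C@](C)(CCC[C@H]2C(=O)OCC[Si](C)(C)C)C1C(O)C[C@H](C)CCO[Si](C)(C)C(C)(C)C | intermediate
16 | C11 methanesulfonate of 15 | O=C1CC[C@H]2[C@](C)(CCC[C@H]2C(=O)OCC[Si](C)(C)C)C1C(OS(C)(=O)=O)C[C@H](C)CCO[Si](C)(C)C(C)(C)C | intermediate (not isolated)
17 | 2-(trimethylsilyl)ethyl 15-(TBS-oxy)-8-oxo-17,18-dinorlabd-9(11)-en-19-oate (4β-H, 5β-H, 10β-CH3; E/Z mixture) | O=C1CC[C@H]2[C@](C)(CCC[C@H]2C(=O)OCC[Si](C)(C)C)C1=CC[C@H](C)CCO[Si](C)(C)C(C)(C)C | intermediate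
18 | 2-(trimethylsilyl)ethyl (13S)-15-(TBS-oxy)-8-oxo-17,18-dinorlabdan-19-oate (4β-H, 5β-H, 9β-H, 10β-CH3) | O=C1CC[C@H]2[C@](C)(CCC[C@H]2C(=O)OCC[Si](C)(C)C)[C@@H]1CC[C@H](C)CCO[Si](C)(C)C(C)(C)C | intermediate
19 | 2-(trimethylsilyl)ethyl (13S)-15-(TBS-oxy)-18-norlabd-8(17)-en-19-oate (4β-H, 5β-H, 9β-H, 10β-CH3) | C=C1CC[C@H]2[C@](C)(CCC[C@H]2C(=O)OCC[Si](C)(C)C)[C@@H]1CC[C@H](C)CCO[Si](C)(C)C(C)(C)C | intermediate
20 | lithium ester enolate of 19 (C4 trigonal) | C=C1CC[C@H]2[C@](C)(CCCC2=C(O[Li])OCC[Si](C)(C)C)[C@@H]1CC[C@H](C)CCO[Si](C)(C)C(C)(C)C | intermediate (not isolated)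
21 | 2-(trimethylsilyl)ethyl (4S,5S,9R,10R,13S)-15-(TBS-oxy)labd-8(17)-en-19-oate | C=C1CC[C@H]2[C@](C)(CCC[C@]2(C)C(=O)OCC[Si](C)(C)C)[C@@H]1CC[C@H](C)CCO[Si](C)(C)C(C)(C)C | intermediate
22 | 2-(trimethylsilyl)ethyl (4S,5S,9R,10R,13S)-15-hydroxylabd-8(17)-en-19-oate | C=C1CC[C@H]2[C@](C)(CCC[C@]2(C)C(=O)OCC[Si](C)(C)C)[C@@H]1CC[C@H](C)CCO | intermediate
23 | caffeic acid, (E)-3-(3,4-dihydroxyphenyl)prop-2-enoic acid | OC(=O)/C=C/c1ccc(O)c(O)c1 | starting material
24 | tert-butyldimethylsilyl (E)-3-[3,4-bis(tert-butyldimethylsilyloxy)phenyl]prop-2-enoate | CC(C)(C)[Si](C)(C)OC(=O)/C=C/c1ccc(O[Si](C)(C)C(C)(C)C)c(O[Si](C)(C)C(C)(C)C)c1 | intermediate (not isolated)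
25 | (E)-3-[3,4-bis(tert-butyldimethylsilyloxy)phenyl]prop-2-enoic acid | OC(=O)/C=C/c1ccc(O[Si](C)(C)C(C)(C)C)c(O[Si](C)(C)C(C)(C)C)c1 | intermediate
26 | 2-(trimethylsilyl)ethyl (4S,5S,9R,10R,13S)-15-{(E)-3-[3,4-bis(tert-butyldimethylsilyloxy)phenyl]prop-2-enoyloxy}labd-8(17)-en-19-oate | C=C1CC[C@H]2[C@](C)(CCC[C@]2(C)C(=O)OCC[Si](C)(C)C)[C@@H]1CC[C@H](C)CCOC(=O)/C=C/c1ccc(O[Si](C)(C)C(C)(C)C)c(O[Si](C)(C)C(C)(C)C)c1 | intermediate
27 | (4S,5S,9R,10R,13S)-15-[(E)-3-(3,4-dihydroxyphenyl)prop-2-enoyloxy]labd-8(17)-en-19-oic acid | C=C1CC[C@H]2[C@](C)(CCC[C@]2(C)C(=O)O)[C@@H]1CC[C@H](C)CCOC(=O)/C=C/c1ccc(O)c(O)c1 | target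

Total step count: 18. Longest linear sequence: 13 steps (1, 2, 4, 5, 6, 10, 11, 12, 13, 14, 15, 17, 18).

Steps most likely to fail

Step 10 (key step). The C8 enolate may be quenched by proton transfer from the enolisable aldehyde, or the aldolate may revert before work-up. Slow conjugate addition to the β,β-disubstituted enone may also leave time for enolate equilibration towards C7. Fallback: setting out from 9, the conjugate addition is run with Me2CuLi in the presence of TMSCl (Et2O/THF, −78 °C) and the enolate is isolated as the trimethylsilyl enol ether F1. A Mukaiyama aldol reaction of F1 with aldehyde 13 (BF3·OEt2, CH2Cl2, −78 °C) then forms the C9–C11 bond under Lewis-acid instead of basic enolate conditions and comes back to the route at 15.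

Step 14. Enolisation of the hindered axial C4–H (syn-axial to the C10 methyl) by the amide base may be incomplete, so that starting ester is returned or the base attacks elsewhere. Fallback: setting out from 19, DIBAL-H reduction gives the C19 primary alcohol F2 and Dess–Martin oxidation the aldehyde F3. Its far more acidic α-hydrogen allows enolisation under equilibrating conditions (t-BuOK, THF; then MeI), giving the quaternary aldehyde F4 by the same equatorial α-face attack. Pinnick oxidation (NaClO2, NaH2PO4, 2-methyl-2-butene) gives the acid F5, and Mitsunobu esterification with 2-(trimethylsilyl)ethanol (PPh3, DIAD) comes back to the route at 21.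

Step 4. Stoichiometric Et2AlCl may ionise the dioxolane or polymerise the diene faster than cycloaddition occurs, or the ortho regiocontrol of the 1,2-disubstituted diene may erode. Fallback: setting out from diene 4, a catalytic enantioselective Diels–Alder reaction is run with 2-(trimethylsilyl)ethyl acrylate F6 (from acryloyl chloride and 2-(trimethylsilyl)ethanol, Et3N). A chiral proline-derived oxazaborolidinium catalyst is used (10–20 mol%, CH2Cl2, −78 °C), with the enantiomer chosen to expose the acrylate Cα-si face. This should give ester 8 directly and comes back to the route at 8 without the aluminium Lewis acid and the auxiliary exchange.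

Further compounds
F1 | step 10 | 2-(trimethylsilyl)ethyl 8-(trimethylsilyloxy)-17,18-dinorlabd-8-en-19-oate fragment lacking the side chain (trimethylsilyl enol ether of the C10-methylated cis-decalone; 4β-H, 5β-H, 10β-CH3) | C[Si](C)(C)OC=1CC[C@H]2[C@](C)(CCC[C@H]2C(=O)OCC[Si](C)(C)C)C=1
F2 | step 14 | (13S)-15-(TBS-oxy)-18-norlabd-8(17)-en-19-ol (4β-H, 5β-H, 9β-H, 10β-CH3) | C=C1CC[C@H]2[C@](C)(CCC[C@H]2CO)[C@@H]1CC[C@H](C)CCO[Si](C)(C)C(C)(C)C
F3 | step 14 | (13S)-15-(TBS-oxy)-18-norlabd-8(17)-en-19-al (4β-H, 5β-H, 9β-H, 10β-CH3) | C=C1CC[C@H]2[C@](C)(CCC[C@H]2C=O)[C@@H]1CC[C@H](C)CCO[Si](C)(C)C(C)(C)C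
F4 | step 14 | (4S,5S,9R,10R,13S)-15-(TBS-oxy)labd-8(17)-en-19-al | C=C1CC[C@H]2[C@](C)(CCC[C@]2(C)C=O)[C@@H]1CC[C@H](C)CCO[Si](C)(C)C(C)(C)C
F5 | step 14 | (4S,5S,9R,10R,13S)-15-(TBS-oxy)labd-8(17)-en-19-oic acid | C=C1CC[C@H]2[C@](C)(CCC[C@]2(C)C(=O)O)[C@@H]1CC[C@H](C)CCO[Si](C)(C)C(C)(C)C
F6 | step 4 | 2-(trimethylsilyl)ethyl acrylate | C=CC(=O)OCC[Si](C)(C)C
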